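Ring A is locally mirror-symmetric about its C6···C8a axis: with ring C opened at C4–C4a, the pairs C5-O/C7-O and C4a/C8 become equivalent. The route therefore hangs the complete, (S)-configured C2–C3–C4 chain on O1 of a symmetric 4-geranyl-3,5-bis(methoxymethoxy)phenol and closes the pyranone last by a Parham cyclization: iodine–lithium exchange at one of the two equivalent ortho carbons, then 6-exo attack on a tethered Weinreb amide, forges C4–C4a. Symmetry leaves the 6-geranyl (never the 8-geranyl) isomer as the only possible product, the base-labile ketone is unveiled only at the quench, and C2, set earlier by Mitsunobu inversion of a commercial (R)-carbinol, is not touched.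

Key step: step 7

Remark: flavanone numbering (O1, C2, C3, C4, C4a, C5–C8, C8a) is used; geranyl = (2E)-3,7-dimethylocta-2,6-dien-1-yl; MOM = methoxymethyl; the target is read as (2S)-6-geranylpinocembrin.

Step 1
Reactants: 1 resorcinol
Product: 2 1,3-bis(methoxymethoxy)benzene
Conditions: NaH, MOMCl, DMF, 0 °C to rt
Reagents that add atoms: chloromethyl methyl ether (MOMCl), COCCl
Why: Williamson-type O-alkylation of the sodium bis-phenoxide with the reactive chloromethyl ether should go to completion, and the MOM acetals later serve as ortho-directing groups that resist organolithium reagents.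

Step 2
Reactants: 2 1,3-bis(methoxymethoxy)benzene; 3 geranyl bromide
Product: 5 2-geranyl-1,3-bis(methoxymethoxy)benzene, via the C2 aryllithium 4 (not isolated)
Conditions: n-BuLi, THF, 0 °C to rt; then CuI (10 mol%), 3, −78 °C to rt
Reagents that add atoms: none
Why: Directed ortho-metalation removes the proton flanked by both OMOM groups, and copper-catalysed SN2 allylation of the aryllithium with the primary allylic bromide should deliver the linear E-geranyl unit without creating a stereocentre.

Step 3
Reactants: 5 2-geranyl-1,3-bis(methoxymethoxy)benzene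
Product: 7 4-geranyl-3,5-bis(methoxymethoxy)phenol, via the aryl pinacol boronate 6 (not isolated)
Conditions: [Ir(OMe)(cod)]2 (1.5 mol%), dtbpy (3 mol%), B2pin2, THF, 60 °C; then NaBO3·4H2O, THF/H2O, rt
Reagents that add atoms: bis(pinacolato)diboron, CC1(C)OB(OC1(C)C)B1OC(C)(C)C(C)(C)O1 (the boron group of 6); sodium perborate, [Na+].[Na+].O[B-]1(O)OO[B-](O)(O)OO1 (the phenol oxygen of 7)
Why: Iridium-catalysed aromatic C–H borylation is sterically controlled and the C–H para to the geranyl group is the only ring C–H without an ortho substituent, while the hindered trisubstituted alkenes should stay untouched; perborate oxidation of the carbon–boron bond then gives the phenol without epoxidising the alkenes.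

Step 4
Reactants: 7 4-geranyl-3,5-bis(methoxymethoxy)phenol
Product: 8 4-geranyl-2-iodo-3,5-bis(methoxymethoxy)phenol
Conditions: NIS (1.0 equiv), CH2Cl2, −40 to 0 °C
Reagents that add atoms: N-iodosuccinimide, O=C1CCC(=O)N1I
Why: Electrophilic aromatic iodination of the very electron-rich phenol at one of its two equivalent ortho positions (the only ring C–H left) should be far faster than attack of NIS on an unactivated alkene in an aprotic medium, and one equivalent limits it to mono-iodination.

Step 5
Reactants: 9 ethyl (R)-3-hydroxy-3-phenylpropanoate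
Product: 10 (R)-3-hydroxy-N-methoxy-N-methyl-3-phenylpropanamide
Conditions: MeNH(OMe)·HCl, iPrMgCl, THF, −20 to 0 °C
Reagents that add atoms: N,O-dimethylhydroxylamine hydrochloride, CNOC.Cl
Why: Aminolysis of the ester by the chloromagnesium amide made in the flask (Weinreb amide synthesis) should proceed on the magnesium alkoxide of the β-hydroxy ester without touching the carbinol centre, which stays (R).

Step 6
Reactants: 8 4-geranyl-2-iodo-3,5-bis(methoxymethoxy)phenol; 10 (R)-3-hydroxy-N-methoxy-N-methyl-3-phenylpropanamide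
Product: 11 (3S)-3-[4-geranyl-2-iodo-3,5-bis(methoxymethoxy)phenoxy]-N-methoxy-N-methyl-3-phenylpropanamide
Conditions: PPh3, DIAD, toluene, 0 °C to rt
Reagents that add atoms: none
Why: Mitsunobu etherification, in which the acidic ortho-iodophenol displaces the benzylic alkoxyphosphonium ion by SN2, should invert the (R)-carbinol to the (S)-aryl ether that becomes C2, with the non-polar solvent and low temperature disfavouring ionisation and elimination.

Step 7
Reactants: 11 (3S)-3-[4-geranyl-2-iodo-3,5-bis(methoxymethoxy)phenoxy]-N-methoxy-N-methyl-3-phenylpropanamide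
Product: 14 (2S)-6-geranyl-5,7-bis(methoxymethoxy)-2-phenylchroman-4-one, via the aryllithium 12 (not isolated), via the lithium hemiaminal chelate 13 (not isolated)
Conditions: n-BuLi (1.05 equiv), THF, −100 to −78 °C; then sat. aq. NH4Cl
Reagents that add atoms: none
Why: Iodine–lithium exchange, faster at −100 °C than addition of n-BuLi to the amide, gives aryllithium 12, which is stabilised by its two ortho oxygens. The carbanion adds 6-exo-trig to the tethered Weinreb amide and closes ring C by forming C4–C4a; the N-methoxy lithium chelate 13 holds the tetrahedral stage until the quench, so the ketone of 14 never meets a carbanion or base and retro-oxa-Michael opening, the racemisation path of flavanones, is shut off. The closest known reaction type is the Parham cyclization of ortho-halo aryl ethers carrying a tethered carboxyl derivative to chroman-4-ones, with an N-methoxy-N-methyl amide as internal electrophile. No stereocentre of the product is created: C2 was fixed in step 6 and lies outside the reacting centres, and the transient C4 aminal centre of 13 is lost on collapse. Regiochemistry needs no control, because the iodine sits on one of two carbons that were equivalent in phenol 7, so only the 6-geranyl skeleton can arise. The competing path, proton transfer from C3 to the aryllithium followed by loss of the aryloxide, should be held back by the low temperature and the high electrophilicity of the chelating amide carbonyl.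

Step 8
Reactants: 14 (2S)-6-geranyl-5,7-bis(methoxymethoxy)-2-phenylchroman-4-one
Product: 15 (2S)-6-geranyl-5,7-dihydroxy-2-phenylchroman-4-one
Conditions: 3 M aq. HCl, MeOH, rt to 40 °C
Reagents that add atoms: none
Why: Acid-catalysed acetal exchange with methanol should remove both MOM groups (the C5 one assisted by the peri carbonyl) under conditions mild enough to leave the geranyl alkenes uncyclised and C2, which epimerises mainly under base, intact.

Compound list
1 | resorcinol | Oc1cccc(O)c1 | starting material
2 | 1,3-bis(methoxymethoxy)benzene | COCOc1cccc(OCOC)c1 | intermediate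
3 | geranyl bromide, (2E)-1-bromo-3,7-dimethylocta-2,6-diene | CC(C)=CCC/C(C)=C/CBr | starting material
4 | 2-lithio-1,3-bis(methoxymethoxy)benzene (C2 aryllithium, not isolated) | COCOc1cccc(OCOC)c1[Li] | intermediate
5 | 2-geranyl-1,3-bis(methoxymethoxy)benzene | CC(C)=CCC/C(C)=C/Cc1c(OCOC)cccc1OCOC | intermediate
6 | 2-[4-geranyl-3,5-bis(methoxymethoxy)phenyl]-4,4,5,5-tetramethyl-1,3,2-dioxaborolane (aryl pinacol boronate, not isolated) | CC(C)=CCC/C(C)=C/Cc1c(OCOC)cc(B2OC(C)(C)C(C)(C)O2)cc1OCOC | intermediate
7 | 4-geranyl-3,5-bis(methoxymethoxy)phenol | CC(C)=CCC/C(C)=C/Cc1c(OCOC)cc(O)cc1OCOC | intermediate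
8 | 4-geranyl-2-iodo-3,5-bis(methoxymethoxy)phenol | CC(C)=CCC/C(C)=C/Cc1c(OCOC)cc(O)c(I)c1OCOC | intermediate
9 | ethyl (R)-3-hydroxy-3-phenylpropanoate | CCOC(=O)C[C@@H](O)c1ccccc1 | starting material
10 | (R)-3-hydroxy-N-methoxy-N-methyl-3-phenylpropanamide | CON(C)C(=O)C[C@@H](O)c1ccccc1 | intermediate
11 | (3S)-3-[4-geranyl-2-iodo-3,5-bis(methoxymethoxy)phenoxy]-N-methoxy-N-methyl-3-phenylpropanamide | CC(C)=CCC/C(C)=C/Cc1c(OCOC)cc(O[C@@H](CC(=O)N(C)OC)c2ccccc2)c(I)c1OCOC | intermediate
12 | (3S)-3-[4-geranyl-2-lithio-3,5-bis(methoxymethoxy)phenoxy]-N-methoxy-N-methyl-3-phenylpropanamide (aryllithium, not isolated) | CC(C)=CCC/C(C)=C/Cc1c(OCOC)cc(O[C@@H](CC(=O)N(C)OC)c2ccccc2)c([Li])c1OCOC | intermediate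
13 | lithium (2S)-6-geranyl-4-[methoxy(methyl)amino]-5,7-bis(methoxymethoxy)-2-phenylchroman-4-olate (chelated tetrahedral adduct, either configuration at C4, not isolated) | CC(C)=CCC/C(C)=C/Cc1c(OCOC)cc2c(c1OCOC)C(O[Li])(N(C)OC)C[C@@H](c1ccccc1)O2 | intermediate
14 | (2S)-6-geranyl-5,7-bis(methoxymethoxy)-2-phenylchroman-4-one | CC(C)=CCC/C(C)=C/Cc1c(OCOC)cc2c(c1OCOC)C(=O)C[C@@H](c1ccccc1)O2 | intermediate
15 | (2S)-6-geranyl-5,7-dihydroxy-2-phenylchroman-4-one, (2S)-6-geranylpinocembrin | CC(C)=CCC/C(C)=C/Cc1c(O)cc2c(c1O)C(=O)C[C@@H](c1ccccc1)O2 | target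

Total step count: 8 (steps 1–4 build the arene, step 5 the chain, steps 6–8 join, cyclise and deprotect).
Longest linear sequence: 7 steps (1, 2, 3, 4, 6, 7, 8, from resorcinol).

Steps most likely to fail

Step 6. The activated carbinol may be lost by elimination to the cinnamoyl amide, or configuration may erode through partial ionisation of the benzylic alkoxyphosphonium ion. The fallback sets out from 8 and comes back to the route at 11; it carries the chain at the alcohol oxidation level, so that no acidifying carbonyl is present during etherification. Commercial (R)-1-phenylpropane-1,3-diol would be silylated at the primary hydroxyl (TBSCl, imidazole, CH2Cl2) to (R)-3-(tert-butyldimethylsilyloxy)-1-phenylpropan-1-ol F1. Mitsunobu coupling of F1 with 8 (PPh3, DIAD, toluene) should give, with inversion, (S)-tert-butyl{3-[4-geranyl-2-iodo-3,5-bis(methoxymethoxy)phenoxy]-3-phenylpropoxy}dimethylsilane F2. TBAF in THF would free (3S)-3-[4-geranyl-2-iodo-3,5-bis(methoxymethoxy)phenoxy]-3-phenylpropan-1-ol F3. Oxidation with TEMPO (cat.) and PhI(OAc)2 in MeCN/H2O should give (3S)-3-[4-geranyl-2-iodo-3,5-bis(methoxymethoxy)phenoxy]-3-phenylpropanoic acid F4. Coupling of F4 with MeNH(OMe)·HCl (EDC·HCl, HOBt, N-methylmorpholine) would then give 11.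

Step 7. The aryllithium may act as a base instead of a nucleophile (proton transfer from C3, then loss of the aryloxide), or n-BuLi may add to the amide before exchange is complete. The fallback sets out from 8 and 10 and comes back at 14; it closes ring C through O1–C2 instead of C4–C4a, with the same symmetry-derived regiocontrol because only the O1 phenol is free. Amide 10 would be silylated (TBSCl, imidazole, DMF) to (R)-3-(tert-butyldimethylsilyloxy)-N-methoxy-N-methyl-3-phenylpropanamide F5. Phenol 8 would be deprotonated with NaH and its iodine exchanged with t-BuLi (2 equiv, THF, −78 °C); acylation of the resulting ortho-metalated phenoxide by F5 should give (R)-3-(tert-butyldimethylsilyloxy)-1-[3-geranyl-6-hydroxy-2,4-bis(methoxymethoxy)phenyl]-3-phenylpropan-1-one F6. Buffered HF·pyridine in THF would give (R)-1-[3-geranyl-6-hydroxy-2,4-bis(methoxymethoxy)phenyl]-3-hydroxy-3-phenylpropan-1-one F7. Intramolecular Mitsunobu etherification of F7 (PPh3, DIAD, THF, 0 °C) should close the ring with inversion at the carbinol to give 14.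

Step 3. The iridium hydride and boryl species, or the pinacolborane formed, may engage the two trisubstituted alkenes (hydroboration, double-bond migration), or conversion may stall. The fallback sets out from 2, uses 3 and comes back at 7; it borylates before the geranyl group is present. The same iridium-catalysed borylation of 2 (the position meta to both OMOM groups) should give 2-[3,5-bis(methoxymethoxy)phenyl]-4,4,5,5-tetramethyl-1,3,2-dioxaborolane F8, oxidised with NaBO3·4H2O to 3,5-bis(methoxymethoxy)phenol F9. Silylation (TIPSCl, imidazole, DMF) would give [3,5-bis(methoxymethoxy)phenoxy]triisopropylsilane F10. Lithiation between the two OMOM groups (n-BuLi, THF, 0 °C) and copper-catalysed allylation with 3 should give [4-geranyl-3,5-bis(methoxymethoxy)phenoxy]triisopropylsilane F11, and TBAF would release 7.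

Further compounds
F1 | step 6 | (R)-3-(tert-butyldimethylsilyloxy)-1-phenylpropan-1-ol | CC(C)(C)[Si](C)(C)OCC[C@@H](O)c1ccccc1
F2 | step 6 | (S)-tert-butyl{3-[4-geranyl-2-iodo-3,5-bis(methoxymethoxy)phenoxy]-3-phenylpropoxy}dimethylsilane | CC(C)=CCC/C(C)=C/Cc1c(OCOC)cc(O[C@@H](CCO[Si](C)(C)C(C)(C)C)c2ccccc2)c(I)c1OCOC
F3 | step 6 | (3S)-3-[4-geranyl-2-iodo-3,5-bis(methoxymethoxy)phenoxy]-3-phenylpropan-1-ol | CC(C)=CCC/C(C)=C/Cc1c(OCOC)cc(O[C@@H](CCO)c2ccccc2)c(I)c1OCOC
F4 | step 6 | (3S)-3-[4-geranyl-2-iodo-3,5-bis(methoxymethoxy)phenoxy]-3-phenylpropanoic acid | CC(C)=CCC/C(C)=C/Cc1c(OCOC)cc(O[C@@H](CC(=O)O)c2ccccc2)c(I)c1OCOC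
F5 | step 7 | (R)-3-(tert-butyldimethylsilyloxy)-N-methoxy-N-methyl-3-phenylpropanamide | CON(C)C(=O)C[C@@H](O[Si](C)(C)C(C)(C)C)c1ccccc1
F6 | step 7 | (R)-3-(tert-butyldimethylsilyloxy)-1-[3-geranyl-6-hydroxy-2,4-bis(methoxymethoxy)phenyl]-3-phenylpropan-1-one | CC(C)=CCC/C(C)=C/Cc1c(OCOC)cc(O)c(c1OCOC)C(=O)C[C@@H](O[Si](C)(C)C(C)(C)C)c1ccccc1
F7 | step 7 | (R)-1-[3-geranyl-6-hydroxy-2,4-bis(methoxymethoxy)phenyl]-3-hydroxy-3-phenylpropan-1-one | CC(C)=CCC/C(C)=C/Cc1c(OCOC)cc(O)c(c1OCOC)C(=O)C[C@@H](O)c1ccccc1
F8 | step 3 | 2-[3,5-bis(methoxymethoxy)phenyl]-4,4,5,5-tetramethyl-1,3,2-dioxaborolane | COCOc1cc(OCOC)cc(B2OC(C)(C)C(C)(C)O2)c1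
F9 | step 3 | 3,5-bis(methoxymethoxy)phenol | COCOc1cc(O)cc(OCOC)c1
F10 | step 3 | [3,5-bis(methoxymethoxy)phenoxy]triisopropylsilane | COCOc1cc(OCOC)cc(O[Si](C(C)C)(C(C)C)C(C)C)c1
F11 | step 3 | [4-geranyl-3,5-bis(methoxymethoxy)phenoxy]triisopropylsilane | CC(C)=CCC/C(C)=C/Cc1c(OCOC)cc(O[Si](C(C)C)(C(C)C)C(C)C)cc1OCOC
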